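**Retrosynthetic overview**

1. Target ⇐ oxan-4-one 11 (axial hydride puts the C4–OH equatorial) ⇐ alkynyl dihydropyranone 10. One hydrogenation saturates C≡C and C5=C6 (sets C6, 2,6-cis) and removes both benzyl groups.
2. Key disconnection: the bond between ring carbon C2 and the first carbon of the arylethyl chain, made as a C(sp3)–C(sp) bond. Terminal aryl alkyne 7 is joined to the flat, achiral 2-aryl-γ-pyrone 5 by a catalytic enantioselective dearomatising alkynylation of its 4-silyloxypyrylium salt.
3. Enabling feature: the only hydroxyl of the oxane ring sits on C4, γ to the ring oxygen O1. At ketone level the ring O1/C2–C6 is a γ-pyrone, and O-silylation of the C4 oxygen aromatises it to a pyrylium. Its free α-carbon (future C2) is the electrophile, while the other α-carbon (C6) is blocked by the syringyl ring.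
4. Ring formation: both benzene rings are bought. The pyran ring is the only ring built (step 3, O1–C bond by addition–elimination) and is never reopened. C2 is set by the catalyst; C6 and C4 are relayed from it.

Key step: step 5

Assumptions: compounds 1, 3 and 6 are taken as commercially available. The sense of induction of the chiral ligand in step 5 is assigned by analogy, and the ligand antipode that gives (R)-10 is the one to be used. Target numbering in the explanations: O1, C2 (carries the arylethyl chain), C3, C4 (OH), C5, C6 (carries the syringyl ring).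

**Route**

Step 1
Reactants: 1 4-(benzyloxy)-3,5-dimethoxybenzoic acid
Product: 2 4-(benzyloxy)-3,5-dimethoxybenzoyl chloride
Conditions: (COCl)2 (1.5 equiv), DMF (cat.), CH2Cl2, 0 °C to rt; concentrate
Reagents that add atoms: oxalyl chloride, O=C(Cl)C(Cl)=O
Why: Vilsmeier-catalysed conversion of an aryl carboxylic acid into its acid chloride; the benzyl and methyl ethers are inert and no stereocentre is involved.

Step 2
Reactants: 2 4-(benzyloxy)-3,5-dimethoxybenzoyl chloride; 3 (E)-4-methoxybut-3-en-2-one
Product: 4 (E)-1-[4-(benzyloxy)-3,5-dimethoxyphenyl]-5-methoxypent-4-ene-1,3-dione (mainly enolised)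
Conditions: 3 (2.0 equiv), LiHMDS (2.0 equiv), THF, −78 °C; then 2 (1.0 equiv), −78 °C; aq. NH4Cl
Reagents that add atoms: none
Why: Kinetic deprotonation of the methyl group of the vinylogous ester gives the cross-conjugated lithium enolate, which is C-acylated by the aroyl chloride (Claisen-type enolate acylation, the second equivalent of enolate taking up the acidic β-diketone proton), so that all five carbons of the future pyran ring are in place.

Step 3
Reactants: 4 (E)-1-[4-(benzyloxy)-3,5-dimethoxyphenyl]-5-methoxypent-4-ene-1,3-dione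
Product: 5 2-[4-(benzyloxy)-3,5-dimethoxyphenyl]-4H-pyran-4-one
Conditions: TFA (0.2 equiv), toluene, rt
Reagents that add atoms: none
Why: Acid-catalysed 6-endo addition of the enol oxygen to the β-methoxy enone followed by loss of methanol (addition–elimination cyclisation to a γ-pyrone) closes the only ring made in the route; no stereocentre is formed.

Step 4
Reactants: 6 4-(benzyloxy)-3-methoxybenzaldehyde
Product: 7 1-(benzyloxy)-4-ethynyl-2-methoxybenzene
Conditions: dimethyl (1-diazo-2-oxopropyl)phosphonate (1.3 equiv), K2CO3 (2 equiv), MeOH–THF, 0 °C to rt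
Reagents that add atoms: dimethyl (1-diazo-2-oxopropyl)phosphonate (Ohira–Bestmann reagent), COP(=O)(OC)C(=[N+]=[N-])C(C)=O
Why: Ohira–Bestmann (Seyferth–Gilbert) homologation, in which the diazomethylphosphonate anion released by methanolysis olefinates the non-enolisable aryl aldehyde and loss of N2 with 1,2-hydrogen shift gives the terminal alkyne.

Step 5
Reactants: 5 2-[4-(benzyloxy)-3,5-dimethoxyphenyl]-4H-pyran-4-one; 7 1-(benzyloxy)-4-ethynyl-2-methoxybenzene
Product: 10 (2R)-6-[4-(benzyloxy)-3,5-dimethoxyphenyl]-2-{[4-(benzyloxy)-3-methoxyphenyl]ethynyl}-2,3-dihydro-4H-pyran-4-one, via silyloxypyrylium triflate 8 (not isolated), via silyl dienol ether 9 (not isolated)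
Conditions: TBSOTf (1.2 equiv), CH2Cl2, 0 °C; then CuI (5 mol %), chiral P,N-ligand of the StackPhos type (6 mol %), 7 (1.3 equiv), i-Pr2NEt (1.5 equiv), toluene–CH2Cl2, −40 °C; then 1 M HCl, THF, 0 °C
Reagents that add atoms: none
Why: Proposed new method: TBSOTf silylates the carbonyl oxygen of γ-pyrone 5 and so aromatises the ring to 4-silyloxypyrylium 8, while CuI, ligand and i-Pr2NEt turn 7 into a chiral copper(I) acetylide that adds to the only unsubstituted α-carbon of the pyrylium (C2 in target numbering) to give dienol ether 9 and release Cu(I); aqueous acid then protonates C3 and cleaves the O–Si bond to unveil vinylogous ester 10. The closest known reaction type is the copper/chiral P,N-ligand-catalysed enantioselective alkynylation of chromones through in situ 4-silyloxybenzopyrylium triflates (and of N-acylpyridinium and quinolinium ions), together with the racemic addition of organometallics to 4-silyloxypyrylium salts of monocyclic γ-pyrones; the extension asked for here is the monocyclic 2-aryl pyrylium. No ring is closed: the oxygen heterocycle is carried in intact and is dearomatised, so ring size and the C4 oxygen are already in place. The single new stereocentre C2 (R) is set under catalyst control by the ligand on copper, which differentiates the two faces of the planar cation, and it is the only stereocentre of the route that needs an external chiral source. The step needs α-regioselectivity, secured because the other α-carbon (C6) carries the conjugating, electron-rich syringyl ring and the γ-carbon carries OSi, and it needs C–C bond formation in preference to attack by the amine, secured by the soft acetylide and the hindered base. The product is a vinylogous ester and is kept away from base, since β-elimination of the ring oxygen would erase C2.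

Step 6
Reactants: 10 (2R)-6-[4-(benzyloxy)-3,5-dimethoxyphenyl]-2-{[4-(benzyloxy)-3-methoxyphenyl]ethynyl}-2,3-dihydro-4H-pyran-4-one
Product: 11 (2S,6S)-2-(4-hydroxy-3,5-dimethoxyphenyl)-6-[2-(4-hydroxy-3-methoxyphenyl)ethyl]oxan-4-one (2,6-cis)
Conditions: H2 (1 atm), 10% Pd/C, EtOAc–EtOH, rt; stopped when uptake ceases
Reagents that add atoms: none
Why: Heterogeneous hydrogenation should saturate the alkyne, cleave both benzyl ethers and add H2 across the C5=C6 vinylogous ester from the face opposite the C2 side chain, which sets C6 (S) and the 2,6-cis relationship, as expected for hydrogenation of 2,6-disubstituted 2,3-dihydro-4H-pyran-4-ones.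

Step 7
Reactants: 11 (2S,6S)-2-(4-hydroxy-3,5-dimethoxyphenyl)-6-[2-(4-hydroxy-3-methoxyphenyl)ethyl]oxan-4-one
Product: 12 (2S,4R,6S)-2-(4-hydroxy-3,5-dimethoxyphenyl)-6-[2-(4-hydroxy-3-methoxyphenyl)ethyl]oxan-4-ol (all-cis; CNP0302691.1)
Conditions: NaBH4 (3 equiv), MeOH, −20 to 0 °C; aq. NH4Cl
Reagents that add atoms: none
Why: Borohydride reduction in which the small hydride attacks the chair oxan-4-one axially (both ring substituents equatorial), so the new C4–OH (4R) should come out equatorial and cis to both substituents.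

**Compound list**

1 | 4-(benzyloxy)-3,5-dimethoxybenzoic acid | COc1cc(C(=O)O)cc(OC)c1OCc1ccccc1 | starting material
2 | 4-(benzyloxy)-3,5-dimethoxybenzoyl chloride | COc1cc(C(Cl)=O)cc(OC)c1OCc1ccccc1 | intermediate
3 | (E)-4-methoxybut-3-en-2-one | CO/C=C/C(C)=O | starting material
4 | (E)-1-[4-(benzyloxy)-3,5-dimethoxyphenyl]-5-methoxypent-4-ene-1,3-dione | CO/C=C/C(=O)CC(=O)c1cc(OC)c(OCc2ccccc2)c(OC)c1 | intermediate
5 | 2-[4-(benzyloxy)-3,5-dimethoxyphenyl]-4H-pyran-4-one | COc1cc(-c2cc(=O)cco2)cc(OC)c1OCc1ccccc1 | intermediate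
6 | 4-(benzyloxy)-3-methoxybenzaldehyde | COc1cc(C=O)ccc1OCc1ccccc1 | starting material
7 | 1-(benzyloxy)-4-ethynyl-2-methoxybenzene | COc1cc(C#C)ccc1OCc1ccccc1 | intermediate
8 | 2-[4-(benzyloxy)-3,5-dimethoxyphenyl]-4-[(tert-butyldimethylsilyl)oxy]pyrylium trifluoromethanesulfonate | COc1cc(-c2cc(O[Si](C)(C)C(C)(C)C)cc[o+]2)cc(OC)c1OCc1ccccc1.[O-]S(=O)(=O)C(F)(F)F | intermediate
9 | (R)-tert-butyl({6-[4-(benzyloxy)-3,5-dimethoxyphenyl]-2-{[4-(benzyloxy)-3-methoxyphenyl]ethynyl}-2H-pyran-4-yl}oxy)dimethylsilane | COc1cc(C#C[C@H]2C=C(O[Si](C)(C)C(C)(C)C)C=C(c3cc(OC)c(OCc4ccccc4)c(OC)c3)O2)ccc1OCc1ccccc1 | intermediate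
10 | (2R)-6-[4-(benzyloxy)-3,5-dimethoxyphenyl]-2-{[4-(benzyloxy)-3-methoxyphenyl]ethynyl}-2,3-dihydro-4H-pyran-4-one | COc1cc(C#C[C@H]2CC(=O)C=C(c3cc(OC)c(OCc4ccccc4)c(OC)c3)O2)ccc1OCc1ccccc1 | intermediate
11 | (2S,6S)-2-(4-hydroxy-3,5-dimethoxyphenyl)-6-[2-(4-hydroxy-3-methoxyphenyl)ethyl]oxan-4-one | COc1cc(CC[C@H]2CC(=O)C[C@@H](c3cc(OC)c(O)c(OC)c3)O2)ccc1O | intermediate
12 | (2S,4R,6S)-2-(4-hydroxy-3,5-dimethoxyphenyl)-6-[2-(4-hydroxy-3-methoxyphenyl)ethyl]oxan-4-ol | COc1cc(CC[C@H]2C[C@@H](O)C[C@@H](c3cc(OC)c(O)c(OC)c3)O2)ccc1O | target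

**Step count**

Total steps: 7. Longest linear sequence: 6 (steps 1, 2, 3, 5, 6, 7); step 4 is the one-step side branch to the alkyne.

**Steps most likely to fail**

Step 5 (proposed new method). The donor-substituted pyrylium may react sluggishly, the ligand may discriminate its two faces poorly, the 2H-pyran 9 may open electrocyclically, or 10 may racemise by β-elimination before it is isolated.
Fallback, known chemistry, in which the same ring-carbon to alkyne-carbon bond is made by acetylide addition to a lactone carbonyl. It sets out from 7 and from commercial 4-(benzyloxy)-3,5-dimethoxybenzaldehyde and comes back to the route at 11.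
- Methyl (E)-3-methoxybut-2-enoate is converted (LDA, TMSCl, THF, −78 °C) into 1,3-dimethoxy-1-(trimethylsilyloxy)buta-1,3-diene (Brassard's diene) F1.
- F1 undergoes a catalytic enantioselective hetero-Diels–Alder reaction with the aldehyde (chiral Ti(IV)–BINOL-type or TADDOL hydrogen-bond catalyst, then TFA; catalyst antipode chosen for the S product). This should give (S)-6-[4-(benzyloxy)-3,5-dimethoxyphenyl]-4-methoxy-5,6-dihydro-2H-pyran-2-one F2.
- The lithium acetylide of 7 (n-BuLi, THF, −78 °C) adds to the lactone carbonyl of F2. Dilute aqueous acid then dehydrates the lactol and hydrolyses the methyl enol ether to (S)-2-[4-(benzyloxy)-3,5-dimethoxyphenyl]-6-{[4-(benzyloxy)-3-methoxyphenyl]ethynyl}-2,3-dihydro-4H-pyran-4-one F3, in which the aryl-bearing carbon is the stereocentre.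
- Hydrogenation of F3 (H2, Pd/C, EtOAc) should saturate the alkyne and the ring C=C (hydrogen anti to the aryl group, hence 2,6-cis) and remove both benzyl groups, giving 11.

Step 6. Hydrogen may be delivered to the wrong face of C5=C6. The allylic C2–O1 bond may undergo hydrogenolysis while the alkyne passes through the alkene stage, or the benzylic C6–O1 bond may do so after saturation. The aryl-conjugated vinylogous ester may also be reduced incompletely.
Fallback, which separates the three reductions and sets C6 stereoelectronically. It sets out from 10 and comes back at 12.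
- Conjugate reduction of 10 with L-Selectride (THF, −78 °C; axial hydride delivery to C6) should give (2R,6S)-6-[4-(benzyloxy)-3,5-dimethoxyphenyl]-2-{[4-(benzyloxy)-3-methoxyphenyl]ethynyl}oxan-4-one F4 (2,6-cis).
- NaBH4 (MeOH, −20 °C) should give the all-cis alcohol (2S,4S,6R)-2-[4-(benzyloxy)-3,5-dimethoxyphenyl]-6-{[4-(benzyloxy)-3-methoxyphenyl]ethynyl}oxan-4-ol F5.
- Hydrogenation of F5 (H2, Pd/C, EtOAc), now on an ordinary propargylic dialkyl ether, saturates the alkyne and removes both benzyl groups to give 12.

Step 2. O-acylation, double acylation, or Michael-type self-condensation of the methoxyenone enolate may outrun the wanted C-acylation.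
Fallback, which builds the pyranone by cycloaddition and dehydrogenation instead of enolate acylation. It sets out from 3 and comes back at 5.
- 3 is silylated (TMSCl, Et3N, ZnCl2 cat.) to (E)-1-methoxy-3-(trimethylsilyloxy)buta-1,3-diene (Danishefsky's diene) F6.
- Hetero-Diels–Alder reaction of F6 with commercial 4-(benzyloxy)-3,5-dimethoxybenzaldehyde (BF3·OEt2, CH2Cl2, −78 °C, then TFA) gives racemic 2-[4-(benzyloxy)-3,5-dimethoxyphenyl]-2,3-dihydro-4H-pyran-4-one F7.
- The stereocentre of F7 is then removed by α,β-dehydrogenation (IBX, DMSO, 70 °C), which gives 5.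

**Further compounds**

F1 | step 5 | 1,3-dimethoxy-1-(trimethylsilyloxy)buta-1,3-diene (Brassard's diene) | C=C(OC)C=C(OC)O[Si](C)(C)C
F2 | step 5 | (S)-6-[4-(benzyloxy)-3,5-dimethoxyphenyl]-4-methoxy-5,6-dihydro-2H-pyran-2-one | O=C1C=C(OC)C[C@@H](c2cc(OC)c(OCc3ccccc3)c(OC)c2)O1
F3 | step 5 | (S)-2-[4-(benzyloxy)-3,5-dimethoxyphenyl]-6-{[4-(benzyloxy)-3-methoxyphenyl]ethynyl}-2,3-dihydro-4H-pyran-4-one | O=C1C[C@@H](c2cc(OC)c(OCc3ccccc3)c(OC)c2)OC(C#Cc2ccc(OCc3ccccc3)c(OC)c2)=C1
F4 | step 6 | (2R,6S)-6-[4-(benzyloxy)-3,5-dimethoxyphenyl]-2-{[4-(benzyloxy)-3-methoxyphenyl]ethynyl}oxan-4-one | COc1cc(C#C[C@H]2CC(=O)C[C@@H](c3cc(OC)c(OCc4ccccc4)c(OC)c3)O2)ccc1OCc1ccccc1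
F5 | step 6 | (2S,4S,6R)-2-[4-(benzyloxy)-3,5-dimethoxyphenyl]-6-{[4-(benzyloxy)-3-methoxyphenyl]ethynyl}oxan-4-ol | COc1cc(C#C[C@H]2C[C@@H](O)C[C@@H](c3cc(OC)c(OCc4ccccc4)c(OC)c3)O2)ccc1OCc1ccccc1
F6 | step 2 | (E)-1-methoxy-3-(trimethylsilyloxy)buta-1,3-diene (Danishefsky's diene) | CO/C=C/C(=C)O[Si](C)(C)C
F7 | step 2 | rac-2-[4-(benzyloxy)-3,5-dimethoxyphenyl]-2,3-dihydro-4H-pyran-4-one | O=C1C=COC(c2cc(OC)c(OCc3ccccc3)c(OC)c2)C1
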